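# Total synthesis plan for the target (14)

## The problem

1. The target (14) is a linear phloroglucinol tetramer A–O–B–O–C–D. Carbon a1 of ring A is bound through oxygen to b1 of ring B. The neighbouring carbon b6 is bound through oxygen to c1 of ring C. The neighbouring carbon c6 is bound directly to d1 of ring D.
2. The SMILES holds no stereocentre, and ring D is symmetric about the c6–d1 axis. The target is therefore achiral and nothing has to be controlled in space.
3. The difficulty lies in the three inter-ring bonds. Each ends on a carbon flanked by two oxygenated carbons (a1, b6, d1 and also c6). The biaryl carries four ortho oxygens and stands next to the b6–O–c1 ether, so ring C bears two bulky neighbours side by side.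
4. All four rings are very electron-rich. They are poor partners for nucleophilic aromatic substitution and add slowly to low-valent metals. Their boronic acids lose boron easily, and their phenoxides oxidise easily.
5. The ten hydroxyl groups are nearly alike: rings A and B share the 1,2,3,5 pattern and rings C and D the 1,3,5 pattern. A plan must therefore say at every stage which single oxygen is free to carry the next ring.
6. The free polyphenol is sensitive to air and base, so it can only be unveiled in the last step under non-oxidising conditions.
7. The enabling feature is that a1, b6 and c6 are each C-2 of a phloroglucinol ring, flanked by two C–OH and para to a third. This carbon corresponds to the terminal methylene C-6 of a 3,5-dioxohexanoate chain, whose Claisen closure on C-1 gives phloroglucinol. Whatever sits on a1, b6 or c6 (the oxygen of ring B, the oxygen of ring C, ring D) can therefore be placed on an unhindered sp3 CH2 before the ring exists.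

## Retrosynthesis

**Guiding idea.** The crowded bonds resist formation because both partners are finished, hindered, electron-rich arenes. If the cut is moved one bond further, into the ring, the crowded bond survives the disconnection. It becomes an ordinary CH2–O or CH2–aryl bond. The ring is unfolded to a triketide chain, kept masked as a 4-methoxy-2-pyranone. The lactone masks C-1 and C-5, and the enol ether masks C-3 and later serves as the para O-methyl protecting group. One reagent, bromide 2, then acts as a phloroglucinol that is electrophilic at C-2, which is a reversal of its natural polarity.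

**14 ⇒ 13.** Seven O–CH3 bonds are cut.
- Methyl is chosen because three of the seven come built into the pyranone units, one is placed with MeI in step 4 and three come with building block 3.
- Three hydroxyl groups of 13 are already free.
- The forward step must cleave aryl methyl ethers without touching the diaryl ethers or the biaryl.

**13 ⇒ 11.** Ring A is opened at the ring bond a1–a6 instead of the neighbouring a1–O bond. Carbon a6 is rejoined as a lactone carbonyl to the oxygen on a2.
- The hindered diaryl ether a1–O–b1 becomes the primary alkyl aryl ether of 11.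
- The forward reaction needs methoxide to open the lactone, and the α-aryloxy carbon to close on the ester.

**11 ⇒ 10 + 2.** The O–CH2 bond is cut (Williamson).
- The two hydroxyl groups of 10 are equivalent, so no regiochemical question arises and only the degree of alkylation must be held.
- The hydroxyl group left over is the free b5–OH of the target.

**10 ⇒ 8.** Ring B is opened in the same way at b6–b5.
- The most crowded ether, b6–O–c1 beside the biaryl, becomes the CH2–O bond of 8.
- This cut also fixes the order of events. A ring can only be hung on an oxygen of a ring that is already aromatic, so the rings must be grown in the order C, B, A.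

**8 ⇒ 6 + 2.** The O–CH2 bond and one O–CH3 bond are cut.
- The two hydroxyl groups of 6 are again equivalent.
- The second one is capped with MeI, so that after the next fold only ring B offers free hydroxyl groups.

**6 ⇒ 4.** Ring C is opened at c6–c5, and the tetra-ortho-oxygenated biaryl bond becomes the benzyl-type CH2–aryl bond of 4.
- Either ring of the biaryl could be unfolded, since c6 and d1 are both C-2 carbons.
- Ring C is chosen because ring D then comes from a commercial trimethoxyphenyl unit, and because the fold delivers the free c1–OH where ring B must be attached.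
- Compound 4 has no hindered bond at all.

**4 ⇒ 2 + 3.** The CH2–aryl bond is cut (sp3–sp2 Suzuki–Miyaura coupling). The new bond ends on a primary carbon, so the two ortho methoxy groups of 3 count for little.

**2 ⇒ 1.** The C–Br bond is cut (radical bromination of the only allylic-type methyl group). Reagent 2 is used three times and supplies 18 of the 24 ring carbons of 14.

## Roads not taken

**Alternative 1:** (the obvious route)
- *Cut:* the three inter-ring bonds a1–O, b6–O and c6–d1 themselves.
- *Forward key steps:* copper-catalysed Ullmann etherifications of 2,6-dioxygenated phenols with iodides of the type 2-iodo-1,3,5-trimethoxybenzene A1, and a tetra-ortho Suzuki–Miyaura coupling. Both lead to the decamethyl ether A2.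
- *Why the chosen plan is better:* every coupling joins a di-ortho-substituted, electron-rich halide to an equally hindered partner. Insertion of copper or zerovalent palladium is slow for such halides and protodeboronation is fast. Each monomer also needs its own halogenation and an orthogonal protecting group to expose one oxygen at a time. The chosen plan makes no bond between two hindered centres and needs no orthogonal protecting groups.

**Alternative 2:**
- *Cut:* c6–d1 as a union of two carbons of like polarity.
- *Forward key step:* oxidative dehydrodimerisation of 3,5-dimethoxyphenol A3 (FeCl3 or anodic oxidation) to 4,4',6,6'-tetramethoxybiphenyl-2,2'-diol A4, followed by ether formation.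
- *Why the chosen plan is better:* the phenoxyl radical of A3 carries spin at two ortho carbons, at the para carbon and on oxygen. Ortho–para, para–para and C–O coupling therefore compete, and A4 is oxidised more easily than A3. A4 must also be desymmetrised, and both hindered ethers remain unsolved. At best two steps are saved.

**Alternative 3:**
- *Cut:* rings B and D unfolded together from ring C.
- *Forward key step:* a double fold of the doubly armed 6-{[2-({4-methoxy-2-oxo-2H-pyran-6-yl}methoxy)-4,6-dimethoxyphenyl]methyl}-4-methoxy-2H-pyran-2-one A5 to the trimer tetraol A6. This forms two rings in one operation.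
- *Why the chosen plan is better:*
  - In opened A5 the carbanion of each arm lies six atoms from the ketone of the other arm, so an aldol closure to a 2H-chromene competes with both Dieckmann closures.
  - A6 has four phenolic hydroxyl groups of two nearly equal kinds, and nothing in the structure directs the arm for ring A onto ring B alone.
  - A5 itself needs a C-alkylation ortho to a protected phenol, which costs extra steps.
  - Growing one ring at a time always leaves two equivalent hydroxyl groups, so no regiochemical question arises.

Key step: step 3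

Remark: compounds 1 and 3 are taken as commercial, and the target is treated as achiral for the reason given in the first section.

## Steps

Step 1
Reactants: 1 4-methoxy-6-methyl-2H-pyran-2-one
Product: 2 6-(bromomethyl)-4-methoxy-2H-pyran-2-one
Conditions: NBS, AIBN (cat.), PhCF3, reflux
Reagents that add atoms: N-bromosuccinimide, O=C1CCC(=O)N1Br
Why: Wohl–Ziegler bromination; the C-6 methyl group holds the only allylic-type C–H bonds, and radical conditions in a non-polar solvent should suppress ionic bromination at C-3.

Step 2
Reactants: 2 6-(bromomethyl)-4-methoxy-2H-pyran-2-one; 3 (2,4,6-trimethoxyphenyl)boronic acid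
Product: 4 4-methoxy-6-(2,4,6-trimethoxybenzyl)-2H-pyran-2-one
Conditions: Pd(OAc)2 (cat.), SPhos, K3PO4, THF/H2O, 50 °C
Reagents that add atoms: none
Why: Suzuki–Miyaura coupling of an activated primary (benzyl-type) bromide with an arylboronic acid; zerovalent palladium adds quickly to the C–Br bond and the new bond ends on an unhindered CH2, so the two ortho methoxy groups of 3 should matter little. The mild base and temperature limit protodeboronation of 3 and spare the pyranone.

Step 3
Reactants: 4 4-methoxy-6-(2,4,6-trimethoxybenzyl)-2H-pyran-2-one
Product: 6 5-methoxy-2-(2,4,6-trimethoxyphenyl)benzene-1,3-diol, via open-chain keto ester 5 (not isolated)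
Conditions: NaOMe, MeOH, 120 °C (sealed tube), Ar; then aq. HCl
Reagents that add atoms: none
Why: Proposed new method: methoxide adds to the lactone carbonyl of 4 and opens it to the (E)-enol-ether keto ester 5, in which the ester and the ketone arm stay cis on the double bond as they were in the pyranone. Most of 5 rests as the enolate at C-4, which can only close back through oxygen to 4, while the minor enolate at the benzylic C-6 attacks the ester carbon in a Dieckmann condensation. This closes carbocyclic ring C in the 6-(enolendo)-exo-trig mode, and loss of methoxide followed by tautomerisation of the 2-aryl-5-methoxycyclohex-4-ene-1,3-dione to the resorcinol bis-phenoxide makes the closure irreversible and drains the equilibria before it. The closest known reaction types are the conversion of the parent 4-methoxy-6-methyl-2-pyranone into 5-methoxyresorcinol by hot NaOMe, the Claisen-mode folding of pyranone-masked polyketide chains with Mg(OMe)2, and the Dieckmann closure of 6-aryl-5-oxohexanoates (mesityl included) to 2-arylcyclohexane-1,3-diones; their use on a 6-arylmethylpyranone to make a biaryl is new. The aryl group acidifies the C-6 hydrogens compared with the parent methyl group, so a lower temperature than for the parent should suffice. No stereocentre is formed. The step needs C-closure to win over O-closure, which is secured because O-closure is reversible, no other electrophile is present and the aryl methyl ethers are inert to methoxide. The biaryl bond is never made in a crowded state, since it is the CH2–aryl bond of 4 around which the two new ortho oxygens are placed.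

Step 4
Reactants: 6 5-methoxy-2-(2,4,6-trimethoxyphenyl)benzene-1,3-diol; 2 6-(bromomethyl)-4-methoxy-2H-pyran-2-one
Product: 8 6-{[3,5-dimethoxy-2-(2,4,6-trimethoxyphenyl)phenoxy]methyl}-4-methoxy-2H-pyran-2-one, via monoether phenol 7 (not isolated)
Conditions: K2CO3 (1 equiv), DMF, 0 °C to rt, 2 as limiting reagent; then MeI, K2CO3, rt
Reagents that add atoms: iodomethane, CI
Why: Williamson ether synthesis by SN2 at an activated primary bromide; the two hydroxyl groups of 6 are equivalent, so only the degree of alkylation must be held, by keeping base and 2 limiting. Methylation of the remaining hydroxyl group in the same flask ensures that after the next fold only ring B carries free hydroxyl groups.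

Step 5
Reactants: 8 6-{[3,5-dimethoxy-2-(2,4,6-trimethoxyphenyl)phenoxy]methyl}-4-methoxy-2H-pyran-2-one
Product: 10 2-[3,5-dimethoxy-2-(2,4,6-trimethoxyphenyl)phenoxy]-5-methoxybenzene-1,3-diol, via open-chain keto ester 9 (not isolated)
Conditions: NaOMe, MeOH, 120 °C (sealed tube), Ar; then aq. HCl
Reagents that add atoms: none
Why: Proposed new method: the same methoxide opening and 6-(enolendo)-exo-trig Dieckmann closure as in step 3, now through the α-aryloxy enolate of 9, whose C–H bonds are acidified by the aryloxy oxygen, so that the b6–O–c1 ether is present from the start as a primary alkyl aryl ether and ring B is built around it. The closest known reaction types are the hot NaOMe conversion of 4-methoxy-6-methyl-2-pyranone into 5-methoxyresorcinol and the Dieckmann closure of 5-oxohexanoates to cyclohexane-1,3-diones; an aryloxy group on the nucleophilic carbon is new. Aromatisation to the bis-phenoxide makes the closure irreversible, and the biaryl and aryl methyl ethers are inert to methoxide.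

Step 6
Reactants: 10 2-[3,5-dimethoxy-2-(2,4,6-trimethoxyphenyl)phenoxy]-5-methoxybenzene-1,3-diol; 2 6-(bromomethyl)-4-methoxy-2H-pyran-2-one
Product: 11 6-({2-[3,5-dimethoxy-2-(2,4,6-trimethoxyphenyl)phenoxy]-3-hydroxy-5-methoxyphenoxy}methyl)-4-methoxy-2H-pyran-2-one
Conditions: K2CO3 (1 equiv), DMF, 0 °C to rt, 2 as limiting reagent
Reagents that add atoms: none
Why: Williamson ether synthesis as in step 4; the two hydroxyl groups of 10 are equivalent, so monoalkylation gives one constitution only. The second hydroxyl group is the free b5–OH of the target and needs no cap, because no alkylation follows.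

Step 7
Reactants: 11 6-({2-[3,5-dimethoxy-2-(2,4,6-trimethoxyphenyl)phenoxy]-3-hydroxy-5-methoxyphenoxy}methyl)-4-methoxy-2H-pyran-2-one
Product: 13 2-{2-[3,5-dimethoxy-2-(2,4,6-trimethoxyphenyl)phenoxy]-3-hydroxy-5-methoxyphenoxy}-5-methoxybenzene-1,3-diol, via open-chain keto ester 12 (not isolated)
Conditions: NaOMe, MeOH, 120 °C (sealed tube), Ar; then aq. HCl
Reagents that add atoms: none
Why: Proposed new method: a third methoxide opening and 6-(enolendo)-exo-trig Dieckmann closure through the α-aryloxy enolate of 12 builds ring A around the existing a1–O–b1 bond; the b5 phenoxide is meta to the reacting arm and should only be a spectator charge. The closest known reaction type is again the hot NaOMe conversion of 4-methoxy-6-methyl-2-pyranone into 5-methoxyresorcinol, and aromatisation makes the closure irreversible.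

Step 8
Reactants: 13 2-{2-[3,5-dimethoxy-2-(2,4,6-trimethoxyphenyl)phenoxy]-3-hydroxy-5-methoxyphenoxy}-5-methoxybenzene-1,3-diol
Product: 14 target
Conditions: BBr3 (excess), CH2Cl2, −78 °C to rt, Ar; then degassed H2O
Reagents that add atoms: none
Why: Lewis-acid ether cleavage; bromide attacks the methyl carbon of each boron-complexed aryl methyl ether by SN2, a path closed to the diaryl ether oxygens and the biaryl. The acidic, non-oxidising medium suits the sensitive polyphenol.

## Compound list

1 | 4-methoxy-6-methyl-2H-pyran-2-one | COC1=CC(=O)OC(C)=C1 | starting material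
2 | 6-(bromomethyl)-4-methoxy-2H-pyran-2-one | COC1=CC(=O)OC(CBr)=C1 | intermediate
3 | (2,4,6-trimethoxyphenyl)boronic acid | COc1cc(OC)c(B(O)O)c(OC)c1 | starting material
4 | 4-methoxy-6-(2,4,6-trimethoxybenzyl)-2H-pyran-2-one | COC1=CC(=O)OC(Cc2c(OC)cc(OC)cc2OC)=C1 | intermediate
5 | methyl (2E)-3-methoxy-5-oxo-6-(2,4,6-trimethoxyphenyl)hex-2-enoate | COC(=O)/C=C(/OC)CC(=O)Cc1c(OC)cc(OC)cc1OC | intermediate
6 | 5-methoxy-2-(2,4,6-trimethoxyphenyl)benzene-1,3-diol | COc1cc(O)c(-c2c(OC)cc(OC)cc2OC)c(O)c1 | intermediate
7 | 6-{[3-hydroxy-5-methoxy-2-(2,4,6-trimethoxyphenyl)phenoxy]methyl}-4-methoxy-2H-pyran-2-one | COC1=CC(=O)OC(COc2cc(OC)cc(O)c2-c2c(OC)cc(OC)cc2OC)=C1 | intermediate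
8 | 6-{[3,5-dimethoxy-2-(2,4,6-trimethoxyphenyl)phenoxy]methyl}-4-methoxy-2H-pyran-2-one | COC1=CC(=O)OC(COc2cc(OC)cc(OC)c2-c2c(OC)cc(OC)cc2OC)=C1 | intermediate
9 | methyl (2E)-6-[3,5-dimethoxy-2-(2,4,6-trimethoxyphenyl)phenoxy]-3-methoxy-5-oxohex-2-enoate | COC(=O)/C=C(/OC)CC(=O)COc1cc(OC)cc(OC)c1-c1c(OC)cc(OC)cc1OC | intermediate
10 | 2-[3,5-dimethoxy-2-(2,4,6-trimethoxyphenyl)phenoxy]-5-methoxybenzene-1,3-diol | COc1cc(O)c(Oc2cc(OC)cc(OC)c2-c2c(OC)cc(OC)cc2OC)c(O)c1 | intermediate
11 | 6-({2-[3,5-dimethoxy-2-(2,4,6-trimethoxyphenyl)phenoxy]-3-hydroxy-5-methoxyphenoxy}methyl)-4-methoxy-2H-pyran-2-one | COC1=CC(=O)OC(COc2cc(OC)cc(O)c2Oc2cc(OC)cc(OC)c2-c2c(OC)cc(OC)cc2OC)=C1 | intermediate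
12 | methyl (2E)-6-{2-[3,5-dimethoxy-2-(2,4,6-trimethoxyphenyl)phenoxy]-3-hydroxy-5-methoxyphenoxy}-3-methoxy-5-oxohex-2-enoate | COC(=O)/C=C(/OC)CC(=O)COc1cc(OC)cc(O)c1Oc1cc(OC)cc(OC)c1-c1c(OC)cc(OC)cc1OC | intermediate
13 | 2-{2-[3,5-dimethoxy-2-(2,4,6-trimethoxyphenyl)phenoxy]-3-hydroxy-5-methoxyphenoxy}-5-methoxybenzene-1,3-diol | COc1cc(O)c(Oc2cc(OC)cc(O)c2Oc2cc(OC)cc(OC)c2-c2c(OC)cc(OC)cc2OC)c(O)c1 | intermediate
14 | target | Oc1cc(O)c(Oc2cc(O)cc(O)c2Oc2cc(O)cc(O)c2-c2c(O)cc(O)cc2O)c(O)c1 | target

## Step count and least certain steps

Total step count: 8. Longest linear sequence: 8 (steps 1 to 8; reagent 2 from step 1 is used again in steps 4 and 6).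

**Step 3 (key step, labelled).**
- *Risk:* the hindered benzylic enolate may be too scarce or too slow. The material would then only shuttle between pyranone and open chain. At forcing temperature, retro-Claisen cleavage of the ketone or demethylation of the vinylogous ester could take over.
- *Fallback (known chemistry):* it sets out from 3. A Suzuki–Miyaura coupling (Pd2(dba)3, SPhos, K3PO4, toluene, 100 °C) joins 3 with 2-iodo-5-methoxy-1,3-bis(methoxymethoxy)benzene F1. This gives the tetra-ortho-substituted biaryl 5-methoxy-1,3-bis(methoxymethoxy)-2-(2,4,6-trimethoxyphenyl)benzene F2. HCl in MeOH removes both acetals and the route is rejoined at 6.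

**Step 5 (labelled).**
- *Risk:* the closure takes place next to the biaryl and may be slow. Loss of aryloxide from the α-aryloxy ketone under hot methoxide, or air oxidation of the phenoxides, could then compete.
- *Fallback (known chemistry):* it sets out from 6. Monomethylation (MeI, 1 equiv, K2CO3) gives 3,5-dimethoxy-2-(2,4,6-trimethoxyphenyl)phenol F3. An Ullmann coupling with the iodide F1 (CuI, N,N-dimethylglycine, Cs2CO3, dioxane, 110 °C) gives 2-[3,5-dimethoxy-2-(2,4,6-trimethoxyphenyl)phenoxy]-5-methoxy-1,3-bis(methoxymethoxy)benzene F4. HCl in MeOH returns the route to 10.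

**Step 7 (labelled).**
- *Risk:* the extra phenoxide charge may lower the acidity of the reacting CH2 group and slow the closure. The very electron-rich trimer is prone to oxidation during long heating in base.
- *Fallback (known chemistry):* it sets out from 10.
  - Nucleophilic aromatic substitution on 4-fluoro-3,5-dimethoxybenzaldehyde (K2CO3, DMF, 130 °C, aldehyde limiting) gives 4-{2-[3,5-dimethoxy-2-(2,4,6-trimethoxyphenyl)phenoxy]-3-hydroxy-5-methoxyphenoxy}-3,5-dimethoxybenzaldehyde F5.
  - Baeyer–Villiger oxidation (mCPBA) gives the aryl formate 4-{2-[3,5-dimethoxy-2-(2,4,6-trimethoxyphenyl)phenoxy]-3-hydroxy-5-methoxyphenoxy}-3,5-dimethoxyphenyl formate F6.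
  - Methanolysis gives 4-{2-[3,5-dimethoxy-2-(2,4,6-trimethoxyphenyl)phenoxy]-3-hydroxy-5-methoxyphenoxy}-3,5-dimethoxyphenol F7.
  - BBr3 then cleaves its eight methyl ethers, and the route is rejoined at 14.

**Step 2.**
- *Risk:* protodeboronation of the 2,6-dimethoxy-substituted boronic acid may outrun transmetalation, and the bromide may hydrolyse in the aqueous base.
- *Fallback:* it sets out from 1. SeO2 oxidation (dioxane, heat) gives 4-methoxy-2-oxo-2H-pyran-6-carbaldehyde F8. TFA-promoted hydroxyalkylation of 1,3,5-trimethoxybenzene gives the racemic carbinol 6-[hydroxy(2,4,6-trimethoxyphenyl)methyl]-4-methoxy-2H-pyran-2-one F9. Et3SiH reduces F9 in the same flask through its strongly stabilised benzylic cation, and the route is rejoined at 4. The symmetry of the arene removes any regiochemical question.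

**Step 8.**
- *Risk:* cleavage of some of the seven ethers may stay incomplete, and the free decaphenol may oxidise during isolation.
- *Fallback:* it sets out from 13. The crude cleavage product is not isolated but acetylated (Ac2O, pyridine) to the target's decaacetate F10, which is stable and can be purified on silica. Catalytic NaOMe in degassed MeOH under argon, followed by acidic resin, then releases 14.

## Further compounds

F1 | step 3 | 2-iodo-5-methoxy-1,3-bis(methoxymethoxy)benzene | COCOc1cc(OC)cc(OCOC)c1I
F2 | step 3 | 5-methoxy-1,3-bis(methoxymethoxy)-2-(2,4,6-trimethoxyphenyl)benzene | COCOc1cc(OC)cc(OCOC)c1-c1c(OC)cc(OC)cc1OC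
F3 | step 5 | 3,5-dimethoxy-2-(2,4,6-trimethoxyphenyl)phenol | COc1cc(O)c(-c2c(OC)cc(OC)cc2OC)c(OC)c1
F4 | step 5 | 2-[3,5-dimethoxy-2-(2,4,6-trimethoxyphenyl)phenoxy]-5-methoxy-1,3-bis(methoxymethoxy)benzene | COCOc1cc(OC)cc(OCOC)c1Oc1cc(OC)cc(OC)c1-c1c(OC)cc(OC)cc1OC
F5 | step 7 | 4-{2-[3,5-dimethoxy-2-(2,4,6-trimethoxyphenyl)phenoxy]-3-hydroxy-5-methoxyphenoxy}-3,5-dimethoxybenzaldehyde | COc1cc(C=O)cc(OC)c1Oc1cc(OC)cc(O)c1Oc1cc(OC)cc(OC)c1-c1c(OC)cc(OC)cc1OC
F6 | step 7 | 4-{2-[3,5-dimethoxy-2-(2,4,6-trimethoxyphenyl)phenoxy]-3-hydroxy-5-methoxyphenoxy}-3,5-dimethoxyphenyl formate | COc1cc(OC=O)cc(OC)c1Oc1cc(OC)cc(O)c1Oc1cc(OC)cc(OC)c1-c1c(OC)cc(OC)cc1OC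
F7 | step 7 | 4-{2-[3,5-dimethoxy-2-(2,4,6-trimethoxyphenyl)phenoxy]-3-hydroxy-5-methoxyphenoxy}-3,5-dimethoxyphenol | COc1cc(O)cc(OC)c1Oc1cc(OC)cc(O)c1Oc1cc(OC)cc(OC)c1-c1c(OC)cc(OC)cc1OC
F8 | step 2 | 4-methoxy-2-oxo-2H-pyran-6-carbaldehyde | COC1=CC(=O)OC(C=O)=C1
F9 | step 2 | 6-[hydroxy(2,4,6-trimethoxyphenyl)methyl]-4-methoxy-2H-pyran-2-one (racemic) | COC1=CC(=O)OC(C(O)c2c(OC)cc(OC)cc2OC)=C1
F10 | step 8 | decaacetate of the target | CC(=O)Oc1cc(OC(C)=O)c(Oc2cc(OC(C)=O)cc(OC(C)=O)c2Oc2cc(OC(C)=O)cc(OC(C)=O)c2-c2c(OC(C)=O)cc(OC(C)=O)cc2OC(C)=O)c(OC(C)=O)c1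
A1 | alternative 1 | 2-iodo-1,3,5-trimethoxybenzene | COc1cc(OC)c(I)c(OC)c1
A2 | alternative 1 | deca-O-methyl derivative of the target | COc1cc(OC)c(Oc2cc(OC)cc(OC)c2Oc2cc(OC)cc(OC)c2-c2c(OC)cc(OC)cc2OC)c(OC)c1
A3 | alternative 2 | 3,5-dimethoxyphenol | COc1cc(O)cc(OC)c1
A4 | alternative 2 | 4,4',6,6'-tetramethoxybiphenyl-2,2'-diol | COc1cc(O)c(-c2c(O)cc(OC)cc2OC)c(OC)c1
A5 | alternative 3 | 6-{[2-({4-methoxy-2-oxo-2H-pyran-6-yl}methoxy)-4,6-dimethoxyphenyl]methyl}-4-methoxy-2H-pyran-2-one | COC1=CC(=O)OC(COc2cc(OC)cc(OC)c2CC2=CC(OC)=CC(=O)O2)=C1
A6 | alternative 3 | 2-[2-(2,6-dihydroxy-4-methoxyphenyl)-3,5-dimethoxyphenoxy]-5-methoxybenzene-1,3-diol | COc1cc(O)c(Oc2cc(OC)cc(OC)c2-c2c(O)cc(OC)cc2O)c(O)c1
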